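## Retrosynthetic overview

1. The target is read as epiafzelechin-(4β→8)-epiafzelechin-(4β→8)-4'-O-methylepigallocatechin; the last operation is hydrogenolysis of the dodeca-O-benzyl trimer 17.
2. Key disconnection (ring C of the middle unit, closed last): the C4–C4a bond and the interflavan bond C4(middle)–C8(bottom) are cut together. This returns C4 to a dimethyl acetal on the open-chain aryl ether 14 and releases the bottom unit as flavan nucleophile 3; forward, one acid-triggered operation closes the pyran ring, forms the interflavan bond and sets C4.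
3. Enabling feature: C4 of the middle unit is a doubly benzylic carbon at the aldehyde oxidation level, flanked by two phloroglucinol-type rings (ring A of the middle unit through C4a, ring A of the bottom unit through C8) whose ortho/para oxygens stabilise a cation at C4; C4a is the only free carbon ortho to O1 because C8 carries the top unit.
4. The O1–C2 bond of 14 comes from a Mitsunobu inversion between phenol 13 and the anti three-carbon building block 8 (C2, C3 and the C4 acetal; three steps from two aldehydes). The same two reactions (etherification, annulation/arylation) first build the top unit from 8 and 3,5-bis(benzyloxy)phenol 9, with a second molecule of 9 as the terminating arene.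
5. Order of ring formation: the rings of the bottom unit come from (−)-epigallocatechin (steps 1–2); ring C of the top unit closes in step 7; ring C of the middle unit closes in step 9.

Key step: step 9

Remark: flavan numbering (O1, C2, C3, C4, C4a, C5–C8, C8a; primed numbers for ring B) is used for each unit. All three units are (2R,3R) and both interflavan bonds are trans to the neighbouring C3 oxygen. C4 of 11 and 15 may form as either epimer, since both ionise to the same cation.

## Route

Step 1
Reactants: 1 (−)-epigallocatechin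
Product: 2 4'-O-methyl-(−)-epigallocatechin
Conditions: MeI (1.05 equiv), KHCO3 (1.1 equiv), DMF, argon, dark, 0 °C to rt
Reagents that add atoms: iodomethane, CI
Why: Williamson O-alkylation of the most acidic phenol: the central 4'-OH of the pyrogallol ring gives an anion held by two flanking hydrogen bonds, so one equivalent of hydrogencarbonate and methyl iodide should methylate it in preference to the 3'-, 5'- and ring A phenols, and no stereocentre is touched.

Step 2
Reactants: 2 4'-O-methyl-(−)-epigallocatechin
Product: 3 (2R,3R)-5,7-bis(benzyloxy)-2-[3,5-bis(benzyloxy)-4-methoxyphenyl]chroman-3-ol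
Conditions: BnBr (4.4 equiv), K2CO3 (5 equiv), DMF, argon, 0 °C to rt
Reagents that add atoms: benzyl bromide, BrCc1ccccc1
Why: Williamson benzylation of the four phenols; carbonate does not deprotonate the secondary 3-OH, which stays free, and the low temperature should avoid base-induced epimerisation at C2.

Step 3
Reactants: 4 4-(benzyloxy)benzaldehyde; 5 2,2-dimethoxyacetaldehyde (60% aqueous solution, excess)
Product: 6 (R)-1-[4-(benzyloxy)phenyl]-2-hydroxy-3,3-dimethoxypropan-1-one
Conditions: benzaldehyde lyase (recombinant, Pseudomonas fluorescens), thiamine diphosphate (cat.), MgSO4 (cat.), potassium phosphate buffer pH 7.5/DMSO 4:1, 30 °C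
Reagents that add atoms: none
Why: Thiamine-diphosphate-dependent cross-acyloin (carboligation) reaction in which the aromatic aldehyde is the acyl-anion donor and the non-enolisable dimethoxyacetaldehyde the acceptor; the enzyme should set the carbinol centre as R (the sense it gives for 2-hydroxy-1-arylpropanones), and any self-benzoin of 4 is re-cleaved by the lyase.

Step 4
Reactants: 6 (R)-1-[4-(benzyloxy)phenyl]-2-hydroxy-3,3-dimethoxypropan-1-one
Product: 7 (R)-2-(benzyloxy)-1-[4-(benzyloxy)phenyl]-3,3-dimethoxypropan-1-one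
Conditions: BnBr (2 equiv), Ag2O (1.5 equiv), 4 Å molecular sieves, CH2Cl2, dark, rt
Reagents that add atoms: benzyl bromide, BrCc1ccccc1
Why: Silver-oxide-mediated O-benzylation under non-basic conditions, chosen so that neither the enolisable α-stereocentre of the aryl ketone nor the acetal is disturbed.

Step 5
Reactants: 7 (R)-2-(benzyloxy)-1-[4-(benzyloxy)phenyl]-3,3-dimethoxypropan-1-one
Product: 8 (1S,2S)-2-(benzyloxy)-1-[4-(benzyloxy)phenyl]-3,3-dimethoxypropan-1-ol (anti)
Conditions: Zn(BH4)2 (from ZnCl2 and NaBH4), Et2O, −30 to 0 °C; aqueous NH4Cl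
Reagents that add atoms: none
Why: Chelation-controlled reduction of an α-alkoxy ketone: zinc bridges the carbonyl and benzyloxy oxygens and hydride adds to the face of the five-membered chelate opposite the dimethoxymethyl group, which should set the new carbinol centre as S and give the 1,2-anti alcohol.

Step 6
Reactants: 8 (1S,2S)-2-(benzyloxy)-1-[4-(benzyloxy)phenyl]-3,3-dimethoxypropan-1-ol; 9 3,5-bis(benzyloxy)phenol (1.2 equiv)
Product: 10 1,3-bis(benzyloxy)-5-{[(1R,2S)-2-(benzyloxy)-1-[4-(benzyloxy)phenyl]-3,3-dimethoxypropyl]oxy}benzene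
Conditions: n-Bu3P (1.5 equiv), N,N,N',N'-tetramethylazodicarboxamide (1.5 equiv), toluene, 0 °C to rt
Reagents that add atoms: none
Why: Mitsunobu etherification of a phenol with a secondary benzylic alcohol, in which SN2 displacement of the oxyphosphonium group inverts the benzylic centre (S to R); the inductive pull of the adjacent benzyloxy and acetal groups and the non-polar solvent should hold back ionisation, and because C3 is an acetal and not a carbonyl group the β-elimination typical of β-hydroxy carbonyl compounds is not open.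

Step 7
Reactants: 10 1,3-bis(benzyloxy)-5-{[(1R,2S)-2-(benzyloxy)-1-[4-(benzyloxy)phenyl]-3,3-dimethoxypropyl]oxy}benzene; 9 3,5-bis(benzyloxy)phenol (4 equiv)
Product: 13 3,5-bis(benzyloxy)-2-{(2R,3R)-3,5,7-tris(benzyloxy)-2-[4-(benzyloxy)phenyl]chroman-4β-yl}phenol, via 4-methoxyflavan 11 (not isolated), via flavan-4-yl cation 12 (not isolated)
Conditions: TMSOTf (0.2 equiv), 4 Å molecular sieves, CH2Cl2, slow addition of 10 to 9 and the acid at −78 °C, then −40 °C; Et3N, aqueous work-up
Reagents that add atoms: none
Why: Proposed new method: the acetal is ionised by TMSOTf to an oxocarbenium ion that is attacked by a carbon ortho to the ether oxygen of the 3,5-bis(benzyloxy)phenoxy ring (6-exo-trig Friedel–Crafts closure of ring C) to give 11, which loses methoxide to cation 12 that is captured by 9 at the carbon ortho to its free OH (less hindered than the carbon between the two benzyloxy groups, and any O-adduct re-ionises) on the face anti to the 3-benzyloxy group, so that the new C4 centre is 3,4-trans (4β) under control of the C3 substituent; the closest known reaction types are the acid-mediated cyclisation of 3-aryloxypropanal acetals to 4-alkoxychromans and the Lewis-acid arylation of 4-alkoxyflavans, and the excess of 9 holds back a second flavanylation of the product.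

Step 8
Reactants: 13 3,5-bis(benzyloxy)-2-{(2R,3R)-3,5,7-tris(benzyloxy)-2-[4-(benzyloxy)phenyl]chroman-4β-yl}phenol; 8 (1S,2S)-2-(benzyloxy)-1-[4-(benzyloxy)phenyl]-3,3-dimethoxypropan-1-ol (1.3 equiv)
Product: 14 1,5-bis(benzyloxy)-3-{[(1R,2S)-2-(benzyloxy)-1-[4-(benzyloxy)phenyl]-3,3-dimethoxypropyl]oxy}-2-{(2R,3R)-3,5,7-tris(benzyloxy)-2-[4-(benzyloxy)phenyl]chroman-4β-yl}benzene
Conditions: n-Bu3P (2 equiv), N,N,N',N'-tetramethylazodicarboxamide (2 equiv), toluene (0.5 M), 0 °C to rt
Reagents that add atoms: none
Why: Mitsunobu etherification with inversion at the benzylic carbon as in step 6; the phenolic OH is the only acidic site of 13, and the more nucleophilic trialkylphosphine with the azodicarboxamide at high concentration is meant to compensate for the ortho substituent of the phenol.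

Step 9
Reactants: 14 1,5-bis(benzyloxy)-3-{[(1R,2S)-2-(benzyloxy)-1-[4-(benzyloxy)phenyl]-3,3-dimethoxypropyl]oxy}-2-{(2R,3R)-3,5,7-tris(benzyloxy)-2-[4-(benzyloxy)phenyl]chroman-4β-yl}benzene; 3 (2R,3R)-5,7-bis(benzyloxy)-2-[3,5-bis(benzyloxy)-4-methoxyphenyl]chroman-3-ol (4 equiv)
Product: 17 3,5,7,4'-tetra-O-benzylepiafzelechin-(4β→8)-3,5,7,4'-tetra-O-benzylepiafzelechin-(4β→8)-5,7,3',5'-tetra-O-benzyl-4'-O-methylepigallocatechin, via 4-methoxyflavan dimer 15 (not isolated), via dimeric flavan-4-yl cation 16 (not isolated)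
Conditions: TMSOTf (0.2 equiv), 4 Å molecular sieves, CH2Cl2, slow addition of 14 to 3 and the acid at −78 °C, then −40 °C; Et3N, aqueous work-up
Reagents that add atoms: none
Why: Proposed new method: TMSOTf ionises the dimethyl acetal of 14 to an α-benzyloxy oxocarbenium ion, which is attacked by C4a of ring A of the middle unit in a 6-exo-trig Friedel–Crafts closure (C4–C4a bond) to give 15, and loss of methoxide from 15 gives the flavan-4-yl cation 16 (stabilised by O1 and the 5- and 7-benzyloxy groups), which is captured by C8 of 3. The closest known reaction types are the acid-mediated cyclisation of 3-aryloxypropanal acetals to 4-alkoxychromans, the one-pot cyclisation/arylation of 2-aryloxybenzaldehydes with arenes to 9-arylxanthenes, and the Lewis-acid coupling of 4-alkoxyflavans with flavan nucleophiles; their merger on an open-chain α-alkoxy-β-aryloxy acetal is the untested part. C2 and C3 of the new ring are carried in unchanged from 14, and the new stereocentre C4 is set in the capture step by attack on the half-chair cation anti to the pseudo-axial 3-benzyloxy group (2-aryl equatorial), which is the 3,4-trans (4β) course shown by 2,3-cis flavan-4-yl cations. Regiochemistry of the closure is fixed by the substrate, because C4a is the only free carbon ortho to O1 (the other ortho carbon, C8, carries the top unit), so only the 4→8-linked skeleton can form. The step further needs ring closure to outrun intermolecular attack on the oxocarbenium ion (six-membered transition state onto a triply oxygen-activated carbon), capture by 3 to outrun self-condensation through the free C6 and C8 positions of the top unit (excess 3, slow addition of 14, low temperature), and C8 over C6 selectivity in 3 (C8 lies next to the ring oxygen, C6 between two benzyloxy groups).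

Step 10
Reactants: 17 3,5,7,4'-tetra-O-benzylepiafzelechin-(4β→8)-3,5,7,4'-tetra-O-benzylepiafzelechin-(4β→8)-5,7,3',5'-tetra-O-benzyl-4'-O-methylepigallocatechin
Product: 18 epiafzelechin-(4β→8)-epiafzelechin-(4β→8)-4'-O-methylepigallocatechin (target)
Conditions: H2 (1 atm), Pd(OH)2/C (20 wt%), THF/MeOH/H2O, rt; filtration, Sephadex LH-20, lyophilisation
Reagents that add atoms: none
Why: Catalytic hydrogenolysis of the twelve benzyl ethers (ten aryl, two at the C3 oxygens) under neutral conditions, which should leave the aryl methyl ether, the O1–C2 bonds and the acid-labile interflavan bonds intact and touches no stereocentre.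

## Compound list

1 | (−)-epigallocatechin, (2R,3R)-2-(3,4,5-trihydroxyphenyl)chromane-3,5,7-triol | Oc1c(O)cc([C@H]2Oc3cc(O)cc(O)c3C[C@H]2O)cc1O | starting material
2 | 4'-O-methyl-(−)-epigallocatechin, (2R,3R)-2-(3,5-dihydroxy-4-methoxyphenyl)chromane-3,5,7-triol | COc1c(O)cc([C@H]2Oc3cc(O)cc(O)c3C[C@H]2O)cc1O | intermediate
3 | (2R,3R)-5,7-bis(benzyloxy)-2-[3,5-bis(benzyloxy)-4-methoxyphenyl]chroman-3-ol | COc1c(OCc2ccccc2)cc([C@H]2Oc3cc(OCc4ccccc4)cc(OCc4ccccc4)c3C[C@H]2O)cc1OCc1ccccc1 | intermediate
4 | 4-(benzyloxy)benzaldehyde | O=Cc1ccc(OCc2ccccc2)cc1 | starting material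
5 | 2,2-dimethoxyacetaldehyde | COC(OC)C=O | starting material
6 | (R)-1-[4-(benzyloxy)phenyl]-2-hydroxy-3,3-dimethoxypropan-1-one | COC(OC)[C@@H](O)C(=O)c1ccc(OCc2ccccc2)cc1 | intermediate
7 | (R)-2-(benzyloxy)-1-[4-(benzyloxy)phenyl]-3,3-dimethoxypropan-1-one | COC(OC)[C@@H](OCc1ccccc1)C(=O)c1ccc(OCc2ccccc2)cc1 | intermediate
8 | (1S,2S)-2-(benzyloxy)-1-[4-(benzyloxy)phenyl]-3,3-dimethoxypropan-1-ol (anti) | COC(OC)[C@@H](OCc1ccccc1)[C@@H](O)c1ccc(OCc2ccccc2)cc1 | intermediate
9 | 3,5-bis(benzyloxy)phenol | Oc1cc(OCc2ccccc2)cc(OCc2ccccc2)c1 | starting material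
10 | 1,3-bis(benzyloxy)-5-{[(1R,2S)-2-(benzyloxy)-1-[4-(benzyloxy)phenyl]-3,3-dimethoxypropyl]oxy}benzene | COC(OC)[C@@H](OCc1ccccc1)[C@H](Oc1cc(OCc2ccccc2)cc(OCc2ccccc2)c1)c1ccc(OCc2ccccc2)cc1 | intermediate
11 | (2R,3R)-3,5,7-tris(benzyloxy)-2-[4-(benzyloxy)phenyl]-4-methoxychromane, C4 epimers (not isolated) | COC1c2c(OCc3ccccc3)cc(OCc3ccccc3)cc2O[C@H](c2ccc(OCc3ccccc3)cc2)[C@@H]1OCc1ccccc1 | intermediate
12 | (2R,3R)-3,5,7-tris(benzyloxy)-2-[4-(benzyloxy)phenyl]chroman-4-ylium trifluoromethanesulfonate (not isolated) | [CH+]1c2c(OCc3ccccc3)cc(OCc3ccccc3)cc2O[C@H](c2ccc(OCc3ccccc3)cc2)[C@@H]1OCc1ccccc1.[O-]S(=O)(=O)C(F)(F)F | intermediate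
13 | 3,5-bis(benzyloxy)-2-{(2R,3R)-3,5,7-tris(benzyloxy)-2-[4-(benzyloxy)phenyl]chroman-4β-yl}phenol (aryl group at C4 trans to the 3-benzyloxy group) | Oc1cc(OCc2ccccc2)cc(OCc2ccccc2)c1[C@H]1c2c(OCc3ccccc3)cc(OCc3ccccc3)cc2O[C@H](c2ccc(OCc3ccccc3)cc2)[C@@H]1OCc1ccccc1 | intermediate
14 | 1,5-bis(benzyloxy)-3-{[(1R,2S)-2-(benzyloxy)-1-[4-(benzyloxy)phenyl]-3,3-dimethoxypropyl]oxy}-2-{(2R,3R)-3,5,7-tris(benzyloxy)-2-[4-(benzyloxy)phenyl]chroman-4β-yl}benzene | COC(OC)[C@@H](OCc1ccccc1)[C@H](Oc1cc(OCc2ccccc2)cc(OCc2ccccc2)c1[C@H]1c2c(OCc3ccccc3)cc(OCc3ccccc3)cc2O[C@H](c2ccc(OCc3ccccc3)cc2)[C@@H]1OCc1ccccc1)c1ccc(OCc2ccccc2)cc1 | intermediate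
15 | 3,5,7,4'-tetra-O-benzylepiafzelechin-(4β→8)-3,5,7,4'-tetra-O-benzyl-4-methoxyepiafzelechin, C4 epimers of the lower unit (not isolated) | COC1c2c(OCc3ccccc3)cc(OCc3ccccc3)c([C@H]3c4c(OCc5ccccc5)cc(OCc5ccccc5)cc4O[C@H](c4ccc(OCc5ccccc5)cc4)[C@@H]3OCc3ccccc3)c2O[C@H](c2ccc(OCc3ccccc3)cc2)[C@@H]1OCc1ccccc1 | intermediate
16 | 3,5,7,4'-tetra-O-benzylepiafzelechin-(4β→8)-3,5,7,4'-tetra-O-benzylepiafzelechin-4-ylium trifluoromethanesulfonate (not isolated) | [CH+]1c2c(OCc3ccccc3)cc(OCc3ccccc3)c([C@H]3c4c(OCc5ccccc5)cc(OCc5ccccc5)cc4O[C@H](c4ccc(OCc5ccccc5)cc4)[C@@H]3OCc3ccccc3)c2O[C@H](c2ccc(OCc3ccccc3)cc2)[C@@H]1OCc1ccccc1.[O-]S(=O)(=O)C(F)(F)F | intermediate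
17 | 3,5,7,4'-tetra-O-benzylepiafzelechin-(4β→8)-3,5,7,4'-tetra-O-benzylepiafzelechin-(4β→8)-5,7,3',5'-tetra-O-benzyl-4'-O-methylepigallocatechin (all units 2R,3R; both interflavan bonds 3,4-trans) | COc1c(OCc2ccccc2)cc([C@H]2Oc3c(c(OCc4ccccc4)cc(OCc4ccccc4)c3[C@H]3c4c(OCc5ccccc5)cc(OCc5ccccc5)c([C@H]5c6c(OCc7ccccc7)cc(OCc7ccccc7)cc6O[C@H](c6ccc(OCc7ccccc7)cc6)[C@@H]5OCc5ccccc5)c4O[C@H](c4ccc(OCc5ccccc5)cc4)[C@@H]3OCc3ccccc3)C[C@H]2O)cc1OCc1ccccc1 | intermediate
18 | epiafzelechin-(4β→8)-epiafzelechin-(4β→8)-4'-O-methylepigallocatechin (CNP0146516.1) | COc1c(O)cc([C@H]2Oc3c(c(O)cc(O)c3[C@H]3c4c(O)cc(O)c([C@H]5c6c(O)cc(O)cc6O[C@H](c6ccc(O)cc6)[C@@H]5O)c4O[C@H](c4ccc(O)cc4)[C@@H]3O)C[C@H]2O)cc1O | target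

## Step count and risks

Total step count: 10. Longest linear sequence: 8 steps (steps 3, 4, 5, 6, 7, 8, 9, 10, from 4-(benzyloxy)benzaldehyde).

Steps most likely to fail:

1. Step 9 (proposed new method). What may go wrong: acid-induced scrambling of the existing top–middle C4–aryl bond, self-condensation of the cation through the free ring A positions of the top unit before 3 captures it, or ionisation of the open-chain benzylic aryl ether before ring closure. The fallback sets out from 14 and comes back at 17, and separates ring closure from the union with the third unit using known reaction types only.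
   - Ring closure alone: catalytic camphorsulfonic acid in CH2Cl2/MeOH at 0 °C, where methanol returns the cation to the 4-methoxyflavan dimer 15, which is isolated (acetal–arene cyclisation to a 4-alkoxychroman).
   - O-to-S exchange at C4 with 2-mercaptobenzothiazole and BF3·OEt2 (CH2Cl2, −20 °C) gives 3,5,7,4'-tetra-O-benzylepiafzelechin-(4β→8)-4-(1,3-benzothiazol-2-ylsulfanyl)-3,5,7,4'-tetra-O-benzylepiafzelechin F1.
   - F1 is united with 3 (3 equiv) by thiophilic activation with AgBF4 (THF, 0 °C). This silver-promoted coupling of 4-thioflavans with flavan nucleophiles needs no protic or oxophilic acid, so the existing interflavan bond is spared; attack is again expected anti to the 3-benzyloxy group.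

2. Step 7 (proposed new method). What may go wrong: capture of the open-chain oxocarbenium ion by 9 before ring closure, or flavanylation of 9 at the wrong carbon or twice. The fallback sets out from 10 and comes back at 13. Ring closure is run alone (catalytic camphorsulfonic acid, CH2Cl2/MeOH, 0 °C) and the 4-methoxyflavan 11 is isolated. Then 11 is condensed with 9 (4 equiv) under the established conditions for 4-alkoxyflavan electrophiles (TMSOTf, CH2Cl2, −78 °C), where ring closure can no longer interfere and the stoichiometry of the arylation can be tuned on its own. This fallback makes no compound outside the list (F0).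

3. Step 8. What may go wrong: slow displacement at the ortho-substituted phenol, with elimination or ionisation of the oxyphosphonium intermediate taking over (loss of material or of stereochemical integrity at C2). The fallback sets out from 10 and comes back at 17, and changes the order of the unions so that no hindered phenol has to be alkylated.
   - Part of 10 is first cyclised to the isolated 4-methoxyflavan 11 (as in the fallback for step 7).
   - The annulation/arylation of step 9 is then run on 10 itself with 3 (4 equiv; TMSOTf, CH2Cl2, −78 to −40 °C) to give the middle–bottom dimer 3,5,7,4'-tetra-O-benzylepiafzelechin-(4β→8)-5,7,3',5'-tetra-O-benzyl-4'-O-methylepigallocatechin F2. Ring C of the middle unit is still the last ring to close.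
   - The top unit is attached by the established coupling of a 4-alkoxyflavan with a dimeric nucleophile (11 added slowly to F2, 2 equiv, TMSOTf, CH2Cl2, −78 °C). Attack is expected at C8 of the upper unit of F2 (next to the ring oxygen) and anti to the 3-benzyloxy group of the cation, giving 17.

Further compounds
F1 | step 9 | 3,5,7,4'-tetra-O-benzylepiafzelechin-(4β→8)-4-(1,3-benzothiazol-2-ylsulfanyl)-3,5,7,4'-tetra-O-benzylepiafzelechin (C4 epimers of the lower unit) | C1(Sc2nc3ccccc3s2)c2c(OCc3ccccc3)cc(OCc3ccccc3)c([C@H]3c4c(OCc5ccccc5)cc(OCc5ccccc5)cc4O[C@H](c4ccc(OCc5ccccc5)cc4)[C@@H]3OCc3ccccc3)c2O[C@H](c2ccc(OCc3ccccc3)cc2)[C@@H]1OCc1ccccc1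
F0 | step 7 | none | none
F2 | step 8 | 3,5,7,4'-tetra-O-benzylepiafzelechin-(4β→8)-5,7,3',5'-tetra-O-benzyl-4'-O-methylepigallocatechin | COc1c(OCc2ccccc2)cc([C@H]2Oc3c(c(OCc4ccccc4)cc(OCc4ccccc4)c3[C@H]3c4c(OCc5ccccc5)cc(OCc5ccccc5)cc4O[C@H](c4ccc(OCc5ccccc5)cc4)[C@@H]3OCc3ccccc3)C[C@H]2O)cc1OCc1ccccc1
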